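**Retrosynthetic overview**
1. Target ⇐ syn-dihydroxylation of C11=C12 and acetylation of a C2/C9/C14 triol; ten-membered ring ⇐ ring-closing metathesis at C5=C6 with the CH2Cl group already in place.
2. γ-Lactone (C7, C8, C17) ⇐ chelation-controlled propanoate aldol on a C8 ketone; the C7 vinyl carbinol ⇐ alkoxyallylboration of a C8 aldehyde.
3. C3–C5/C16 chain ⇐ alkylation of a C2 methyl ketone with 3-chloro-2-(chloromethyl)prop-1-ene, then CBS reduction.
4. Key disconnection: the cyclohexene and a temporary C2–O9 lactone form together in an ester-tethered intramolecular Diels–Alder reaction of a dienyl (Z)-3-benzoyloxy-2-methylacrylate, relaying C9 of (R)-glyceraldehyde acetonide to C10, C1 and C14.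
5. Ring order: six-membered ring plus tether lactone (step 7, lactone reopened in step 8) → γ-lactone (step 17) → ten-membered ring (step 18).

Convention (one line): carbons carry the briarane numbers of the target (C15 = CH3 on C1, C16 = CH2Cl, C17/C18/C19 = lactone CH, its CH3 and C=O, C20 = CH3 on C11); the target is (1S,2S,5E,7S,8S,9S,10S,11S,12R,14S,17R); TES = triethylsilyl, TBS = tert-butyldimethylsilyl, MOM = methoxymethyl, Bz = benzoyl, Ipc = isopinocampheyl.

**Step 1**
Reactants: 1 (R)-2,2-dimethyl-1,3-dioxolane-4-carbaldehyde; 2 2-(triphenylphosphoranylidene)propanal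
Product: 3 (2E)-3-[(4S)-2,2-dimethyl-1,3-dioxolan-4-yl]-2-methylprop-2-enal
Conditions: toluene, 60 °C
Reagents that add atoms: none
Why: Wittig olefination with a stabilised ylide is (E)-selective and leaves the C9 stereocentre of the α-alkoxy aldehyde untouched.

**Step 2**
Reactants: 3 (2E)-3-[(4S)-2,2-dimethyl-1,3-dioxolan-4-yl]-2-methylprop-2-enal
Product: 4 (4S)-2,2-dimethyl-4-[(1E)-2-methylbuta-1,3-dien-1-yl]-1,3-dioxolane
Conditions: Ph3PCH3Br, KOtBu, THF, 0 °C
Reagents that add atoms: methyltriphenylphosphonium bromide, C[P+](c1ccccc1)(c1ccccc1)c1ccccc1.[Br-]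
Why: Wittig methylenation of the enal carbonyl gives the (E)-1,3-diene (C10–C13) without touching the existing alkene geometry or C9.

**Step 3**
Reactants: 4 (4S)-2,2-dimethyl-4-[(1E)-2-methylbuta-1,3-dien-1-yl]-1,3-dioxolane
Product: 5 (2S,3E)-4-methylhexa-3,5-diene-1,2-diol
Conditions: AcOH/H2O/THF (3:1:1), 45 °C
Reagents that add atoms: none
Why: Acid-catalysed acetal hydrolysis frees the 1,2-diol, the weak acid being chosen so that the dienylic C9–O bond does not ionise.

**Step 4**
Reactants: 5 (2S,3E)-4-methylhexa-3,5-diene-1,2-diol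
Product: 6 (2S,3E)-4-methyl-1-(triethylsilyloxy)hexa-3,5-dien-2-ol
Conditions: TESCl (1.0 equiv), imidazole, CH2Cl2, −78 °C
Reagents that add atoms: triethylsilyl chloride, CC[Si](Cl)(CC)CC
Why: Kinetic silyl ether formation takes the unhindered primary (C8) hydroxyl and leaves the secondary dienylic C9 hydroxyl free for the tether.

**Step 5**
Reactants: 6 (2S,3E)-4-methyl-1-(triethylsilyloxy)hexa-3,5-dien-2-ol; 7 propanoyl chloride
Product: 8 (2S,3E)-4-methyl-1-(triethylsilyloxy)hexa-3,5-dien-2-yl propanoate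
Conditions: pyridine, DMAP (cat.), CH2Cl2, 0 °C
Reagents that add atoms: none
Why: O-Acylation (esterification) places the future C2–C1–C15 unit on the C9 oxygen.

**Step 6**
Reactants: 8 (2S,3E)-4-methyl-1-(triethylsilyloxy)hexa-3,5-dien-2-yl propanoate
Product: 10 (2S,3E)-4-methyl-1-(triethylsilyloxy)hexa-3,5-dien-2-yl (2Z)-3-(benzoyloxy)-2-methylprop-2-enoate, via lithium formyl-ester enolate 9 (not isolated)
Conditions: LiN(iPr)2, THF, −78 °C; HCO2CH2CF3; then BzCl, −78 → 0 °C
Reagents that add atoms: 2,2,2-trifluoroethyl formate, O=COCC(F)(F)F; benzoyl chloride, O=C(Cl)c1ccccc1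
Why: Crossed Claisen formylation of the ester enolate gives the lithium-chelated (Z)-enolate of the formyl ester, and O-acylation of that chelate keeps the benzoyloxy group cis to the ester carbonyl.

**Step 7**
Reactants: 10 (2S,3E)-4-methyl-1-(triethylsilyloxy)hexa-3,5-dien-2-yl (2Z)-3-(benzoyloxy)-2-methylprop-2-enoate
Product: 11 (3S,3aS,7S,7aR)-4,7a-dimethyl-1-oxo-3-[(triethylsilyloxy)methyl]-1,3,3a,6,7,7a-hexahydro-2-benzofuran-7-yl benzoate (trans-fused; cyclohexene C1/C10–C14 plus C2–O9 lactone)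
Conditions: o-dichlorobenzene (0.01 M), BHT, 180 °C, sealed tube
Reagents that add atoms: none
Why: Intramolecular Diels–Alder reaction of the ester-tethered triene, in which allylic 1,3-strain between the C11 methyl and C9 keeps H9 in the diene plane so the O9-tethered dienophile reaches one diene face only (sets C10), the bulky (Z)-benzoyloxy group and the tether carbonyl take the exo positions with the small methyl endo (trans fusion, sets C1), and the Z geometry is carried suprafacially to C14 (benzoate cis to C2).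

**Step 8**
Reactants: 11 trans-fused lactone benzoate
Product: 12 1-{(1R,2S,6S)-6-hydroxy-2-[(1S)-1-hydroxy-2-(triethylsilyloxy)ethyl]-1,3-dimethylcyclohex-3-en-1-yl}ethan-1-one
Conditions: MeLi (3.3 equiv), THF, −78 °C; aqueous NH4Cl at −78 °C
Reagents that add atoms: methyllithium, [Li]C
Why: Nucleophilic acyl addition of MeLi to the non-enolisable lactone stops at the lithium hemiketal at −78 °C (no over-addition, no retro-aldol) and releases the C2 methyl ketone (new CH3 = C3) and the C9 hydroxyl on quench, while two further equivalents cleave the benzoate to the C14 hydroxyl.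

**Step 9**
Reactants: 12 methyl ketone diol
Product: 13 1-{(1R,2S,6S)-6-(TBS-oxy)-2-[(1S)-1-(TBS-oxy)-2-(TES-oxy)ethyl]-1,3-dimethylcyclohex-3-en-1-yl}ethan-1-one
Conditions: TBSOTf (2.5 equiv), 2,6-lutidine, CH2Cl2, −78 → 0 °C
Reagents that add atoms: tert-butyldimethylsilyl triflate, CC(C)(C)[Si](C)(C)OS(=O)(=O)C(F)(F)F
Why: Silyl triflate silylation protects the C9 and C14 hydroxyls (trapping the open hydroxy ketone form) without enolising the ketone under the weak base.

**Step 10**
Reactants: 13 bis-TBS methyl ketone; 14 3-chloro-2-(chloromethyl)prop-1-ene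
Product: 15 4-(chloromethyl)-1-{(1R,2S,6S)-6-(TBS-oxy)-2-[(1S)-1-(TBS-oxy)-2-(TES-oxy)ethyl]-1,3-dimethylcyclohex-3-en-1-yl}pent-4-en-1-one
Conditions: LiN(iPr)2, THF, −78 °C; then 14 (5 equiv), NaI (cat.), DMPU, −78 → −20 °C
Reagents that add atoms: none
Why: Kinetic enolate alkylation (SN2 at an allylic chloride), in which quaternary C1 leaves only the methyl group enolisable and the excess of symmetric dichloride ensures monoalkylation, bringing in C4, C5 and the chloromethyl carbon C16.

**Step 11**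
Reactants: 15 chloro ketone
Product: 16 (1S)-4-(chloromethyl)-1-{(1S,2S,6S)-6-(TBS-oxy)-2-[(1S)-1-(TBS-oxy)-2-(TES-oxy)ethyl]-1,3-dimethylcyclohex-3-en-1-yl}pent-4-en-1-ol (C2 alcohol)
Conditions: (R)-2-methyl-CBS-oxazaborolidine (0.5 equiv), catecholborane, toluene, −78 → −40 °C
Reagents that add atoms: none
Why: Corey–Bakshi–Shibata reduction, the (R)-catalyst distinguishing the large quaternary C1 from the small CH2 chain to give the (2S)-alcohol under reagent control, with catecholborane leaving the alkenes untouched.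

**Step 12**
Reactants: 16 C2 alcohol
Product: 17 C2 TBS ether of 16 (TBS on O2, O9, O14; TES on O8)
Conditions: TBSOTf, 2,6-lutidine, CH2Cl2, −40 → 0 °C
Reagents that add atoms: tert-butyldimethylsilyl triflate, CC(C)(C)[Si](C)(C)OS(=O)(=O)C(F)(F)F
Why: Silyl triflate silylation caps the hindered C2 hydroxyl so that it cannot form a lactol with the C8 aldehyde made next.

**Step 13**
Reactants: 17 tris-TBS TES ether
Product: 18 C8 aldehyde (17 with CH2OTES replaced by CHO; C9 keeps its OTBS)
Conditions: (COCl)2, DMSO, CH2Cl2, −78 → −30 °C; Et3N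
Reagents that add atoms: none
Why: Swern oxidation conditions cleave and oxidise the primary triethylsilyl ether directly to the aldehyde while the secondary TBS ethers survive, and the low temperature avoids epimerisation at C9.

**Step 14**
Reactants: 18 C8 aldehyde; 19 3-(methoxymethoxy)prop-1-ene
Product: 21 (7S,8R)-syn homoallylic alcohol (C8–OH; C7 carrying OMOM plus the vinyl group C6), via allylborane 20 (not isolated)
Conditions: 19, s-BuLi, THF, −78 °C; (+)-Ipc2BOMe; BF3·OEt2; then 18, −78 °C; NaBO3·4H2O, H2O, rt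
Reagents that add atoms: none
Why: Brown alkoxyallylboration, in which the (Z)-γ-alkoxyallylborane adds through a chair-like six-membered transition state to give the syn product and the Ipc ligands direct attack to the Re face of the aldehyde (matched with its Felkin–Anh preference), so C7 is set (S).

**Step 15**
Reactants: 21 syn alcohol
Product: 22 C8 ketone (C9–OTBS and C7–OMOM on either side)
Conditions: Dess–Martin periodinane, NaHCO3, CH2Cl2, 0 °C → rt
Reagents that add atoms: none
Why: Dess–Martin oxidation under buffered non-basic conditions gives the ketone without epimerising the acidic C7 or C9 positions.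

**Step 16**
Reactants: 22 C8 ketone; 23 methyl propanoate
Product: 25 (8S,17R) aldol adduct (tertiary C8–OH carrying the CH(CH3)CO2CH3 unit; C7–OMOM retained), via cerium enolate 24 (not isolated)
Conditions: 23, LiN(iPr)2, THF–DMPU (4:1), −78 °C; CeCl3; then 22, −78 °C; AcOH quench at −78 °C
Reagents that add atoms: none
Why: Chelation-controlled aldol addition, in which the cerium enolate (CH3 cis to the metal-bound oxygen) adds rather than enolises, chelation by the C7 methoxymethoxy oxygen (Cram chelate) and the Felkin–Anh preference of the C9 silyloxy centre select the same C8 face (8S), and a closed Zimmerman–Traxler transition state places the C17 methyl syn to the new hydroxyl (17R).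

**Step 17**
Reactants: 25 aldol adduct
Product: 27 γ-lactone C19(=O)–O–C7 (C7 vinyl; C8 hydroxyl; C17 methyl), via hydroxy ester 26 (not isolated)
Conditions: Me2BBr, CH2Cl2, −78 °C; aqueous NaHCO3; then PPTS (cat.), toluene, 50 °C
Reagents that add atoms: none
Why: Me2BBr cleaves the acetal-type MOM ether at low temperature without touching the TBS ethers, and the freed C7 hydroxyl then closes the five-membered ring onto the methyl ester under mild acid (lactonisation), leaving C7, C8 and C17 unchanged.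

**Step 18**
Reactants: 27 vinyl lactone with the CH2=C(CH2Cl)CH2CH2 chain
Product: 28 tricyclic tris-TBS ether (ten-membered ring closed at C5=C6; target skeleton with TBS on O2, O9, O14 and C11=C12 alkene)
Conditions: second-generation Hoveyda–Grubbs catalyst (15 mol %), 1,4-benzoquinone, toluene (0.002 M), 100 °C
Reagents that add atoms: none
Why: Ring-closing metathesis between the C7 vinyl group and the 1,1-disubstituted alkene forms the ten-membered ring, whose fused lactone and cyclohexene favour the ring-cis (5E) trisubstituted alkene, and the allylic chloride is tolerated by the Ru carbene.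

**Step 19**
Reactants: 28 tris-TBS ether
Product: 29 C2/C9/C14 triol (C8 tertiary hydroxyl also free)
Conditions: HF·pyridine, pyridine, THF, 0 → 40 °C
Reagents that add atoms: none
Why: Fluoride-mediated desilylation removes the three TBS ethers without affecting the lactone, the allylic chloride or the tertiary alcohol.

**Step 20**
Reactants: 29 triol
Product: 30 2,9,14-triacetate with C11=C12 alkene
Conditions: Ac2O, pyridine, DMAP (cat.), CH2Cl2, rt
Reagents that add atoms: acetic anhydride, CC(=O)OC(C)=O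
Why: DMAP-catalysed acetylation esterifies the three secondary hydroxyls, whereas the hindered tertiary C8 hydroxyl does not react.

**Step 21**
Reactants: 30 triacetate
Product: 31 CNP0211628.2 (target)
Conditions: OsO4 (5 mol %), NMO, acetone–H2O (10:1), 0 °C
Reagents that add atoms: osmium tetroxide, O=[Os](=O)(=O)=O; N-methylmorpholine N-oxide, C[N+]1([O-])CCOCC1; water, O
Why: Upjohn syn-dihydroxylation, in which OsO4 takes the electron-rich C11=C12 bond rather than C5=C6 (deactivated by the allylic chloride and acyloxy groups) and adds from the face of H10, opposite the C9 branch on C10 and the C15 methyl, to give the cis-diol (11S,12R).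

**Compound list**
1 | (R)-2,2-dimethyl-1,3-dioxolane-4-carbaldehyde | O=C[C@H]1COC(C)(C)O1 | starting material
2 | 2-(triphenylphosphoranylidene)propanal | CC(C=O)=P(c1ccccc1)(c1ccccc1)c1ccccc1 | starting material
3 | (2E)-3-[(4S)-2,2-dimethyl-1,3-dioxolan-4-yl]-2-methylprop-2-enal | O=C/C(C)=C/[C@H]1COC(C)(C)O1 | intermediate
4 | (4S)-2,2-dimethyl-4-[(1E)-2-methylbuta-1,3-dien-1-yl]-1,3-dioxolane | C=C/C(C)=C/[C@H]1COC(C)(C)O1 | intermediate
5 | (2S,3E)-4-methylhexa-3,5-diene-1,2-diol | C=C/C(C)=C/[C@H](O)CO | intermediate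
6 | (2S,3E)-4-methyl-1-(triethylsilyloxy)hexa-3,5-dien-2-ol | C=C/C(C)=C/[C@H](O)CO[Si](CC)(CC)CC | intermediate
7 | propanoyl chloride | CCC(=O)Cl | starting material
8 | (2S,3E)-4-methyl-1-(triethylsilyloxy)hexa-3,5-dien-2-yl propanoate | C=C/C(C)=C/[C@H](OC(=O)CC)CO[Si](CC)(CC)CC | intermediate
9 | lithium (Z)-enolate of the 2-formylpropanoate of 6 (not isolated) | C=C/C(C)=C/[C@H](OC(=O)/C(C)=C\[O-])CO[Si](CC)(CC)CC.[Li+] | intermediate
10 | (2S,3E)-4-methyl-1-(triethylsilyloxy)hexa-3,5-dien-2-yl (2Z)-3-(benzoyloxy)-2-methylprop-2-enoate | C=C/C(C)=C/[C@H](OC(=O)/C(C)=C\OC(=O)c1ccccc1)CO[Si](CC)(CC)CC | intermediate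
11 | (3S,3aS,7S,7aR)-4,7a-dimethyl-1-oxo-3-[(triethylsilyloxy)methyl]-1,3,3a,6,7,7a-hexahydro-2-benzofuran-7-yl benzoate | O=C1O[C@H](CO[Si](CC)(CC)CC)[C@H]2C(C)=CC[C@H](OC(=O)c3ccccc3)[C@]12C | intermediate
12 | 1-{(1R,2S,6S)-6-hydroxy-2-[(1S)-1-hydroxy-2-(triethylsilyloxy)ethyl]-1,3-dimethylcyclohex-3-en-1-yl}ethan-1-one | CC(=O)[C@@]1(C)[C@@H](O)CC=C(C)[C@@H]1[C@H](O)CO[Si](CC)(CC)CC | intermediate
13 | bis-TBS ether of 12 (O9 and O14) | CC(=O)[C@@]1(C)[C@@H](O[Si](C)(C)C(C)(C)C)CC=C(C)[C@@H]1[C@H](O[Si](C)(C)C(C)(C)C)CO[Si](CC)(CC)CC | intermediate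
14 | 3-chloro-2-(chloromethyl)prop-1-ene | C=C(CCl)CCl | starting material
15 | C2 ketone with CH2CH2C(=CH2)CH2Cl chain (13 alkylated at C3) | ClCC(=C)CCC(=O)[C@@]1(C)[C@@H](O[Si](C)(C)C(C)(C)C)CC=C(C)[C@@H]1[C@H](O[Si](C)(C)C(C)(C)C)CO[Si](CC)(CC)CC | intermediate
16 | (2S)-alcohol from 15 | ClCC(=C)CC[C@H](O)[C@@]1(C)[C@@H](O[Si](C)(C)C(C)(C)C)CC=C(C)[C@@H]1[C@H](O[Si](C)(C)C(C)(C)C)CO[Si](CC)(CC)CC | intermediate
17 | C2 TBS ether of 16 | ClCC(=C)CC[C@H](O[Si](C)(C)C(C)(C)C)[C@@]1(C)[C@@H](O[Si](C)(C)C(C)(C)C)CC=C(C)[C@@H]1[C@H](O[Si](C)(C)C(C)(C)C)CO[Si](CC)(CC)CC | intermediate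
18 | C8 aldehyde | ClCC(=C)CC[C@H](O[Si](C)(C)C(C)(C)C)[C@@]1(C)[C@@H](O[Si](C)(C)C(C)(C)C)CC=C(C)[C@@H]1[C@H](O[Si](C)(C)C(C)(C)C)C=O | intermediate
19 | 3-(methoxymethoxy)prop-1-ene | C=CCOCOC | starting material
20 | [(2Z)-3-(methoxymethoxy)prop-2-en-1-yl]bis(isopinocampheyl)borane from (+)-Ipc2BOMe (not isolated) | COCO/C=C\CB([C@H]1C[C@H]2C[C@@H]([C@@H]1C)C2(C)C)[C@H]1C[C@H]2C[C@@H]([C@@H]1C)C2(C)C | intermediate
21 | (7S,8R)-syn C8 alcohol with C7–OMOM and vinyl | ClCC(=C)CC[C@H](O[Si](C)(C)C(C)(C)C)[C@@]1(C)[C@@H](O[Si](C)(C)C(C)(C)C)CC=C(C)[C@@H]1[C@H](O[Si](C)(C)C(C)(C)C)[C@H](O)[C@@H](OCOC)C=C | intermediate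
22 | C8 ketone | ClCC(=C)CC[C@H](O[Si](C)(C)C(C)(C)C)[C@@]1(C)[C@@H](O[Si](C)(C)C(C)(C)C)CC=C(C)[C@@H]1[C@H](O[Si](C)(C)C(C)(C)C)C(=O)[C@@H](OCOC)C=C | intermediate
23 | methyl propanoate | CCC(=O)OC | starting material
24 | Cl2Ce enolate of methyl propanoate, CH3 cis to OCe (not isolated) | C/C=C(/OC)O[Ce](Cl)Cl | intermediate
25 | aldol adduct: (8S) tertiary alcohol with (17R) methyl ester side chain and C7–OMOM | ClCC(=C)CC[C@H](O[Si](C)(C)C(C)(C)C)[C@@]1(C)[C@@H](O[Si](C)(C)C(C)(C)C)CC=C(C)[C@@H]1[C@H](O[Si](C)(C)C(C)(C)C)[C@](O)([C@@H](C)C(=O)OC)[C@@H](OCOC)C=C | intermediate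
26 | C7 hydroxy ester after MOM removal (not isolated) | ClCC(=C)CC[C@H](O[Si](C)(C)C(C)(C)C)[C@@]1(C)[C@@H](O[Si](C)(C)C(C)(C)C)CC=C(C)[C@@H]1[C@H](O[Si](C)(C)C(C)(C)C)[C@](O)([C@@H](C)C(=O)OC)[C@@H](O)C=C | intermediate
27 | γ-lactone with C7 vinyl, C8–OH and C17 methyl | ClCC(=C)CC[C@H](O[Si](C)(C)C(C)(C)C)[C@@]1(C)[C@@H](O[Si](C)(C)C(C)(C)C)CC=C(C)[C@@H]1[C@H](O[Si](C)(C)C(C)(C)C)[C@@]2(O)[C@H](C=C)OC(=O)[C@@H]2C | intermediate
28 | tricyclic 2,9,14-tris-TBS ether with C11=C12 alkene | CC(C)(C)[Si](C)(C)O[C@H]1CC/C(CCl)=C\[C@@H]2OC(=O)[C@H](C)[C@@]2(O)[C@@H](O[Si](C)(C)C(C)(C)C)[C@H]2C(C)=CC[C@H](O[Si](C)(C)C(C)(C)C)[C@]12C | intermediate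
29 | 2,9,14-triol with C11=C12 alkene | O[C@H]1CC/C(CCl)=C\[C@@H]2OC(=O)[C@H](C)[C@@]2(O)[C@@H](O)[C@H]2C(C)=CC[C@H](O)[C@]12C | intermediate
30 | 2,9,14-triacetate with C11=C12 alkene | CC(=O)O[C@H]1CC/C(CCl)=C\[C@@H]2OC(=O)[C@H](C)[C@@]2(O)[C@@H](OC(C)=O)[C@H]2C(C)=CC[C@H](OC(C)=O)[C@]12C | intermediate
31 | CNP0211628.2 | CC(=O)O[C@H]1CC/C(CCl)=C\[C@@H]2OC(=O)[C@H](C)[C@@]2(O)[C@@H](OC(C)=O)[C@H]2[C@](C)(O)[C@H](O)C[C@H](OC(C)=O)[C@]12C | target

**Step count and risks**
Total step count: 21. Longest linear sequence: 21 steps (1 → 31); every other input is used as bought.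

The three steps most likely to fail are the cycloaddition (step 7), the ketone aldol (step 16) and the macrocyclisation (step 18).

In step 7 the benzoyloxy-substituted dienophile is only moderately activated and an ester tether cyclises reluctantly, so conversion may be low or the cis-fused lactone may compete. The fallback sets out from 6 and comes back at 11. It replaces the covalent tether by a metal template. Methyl propanoate 23 is formylated and O-benzoylated as in step 6 to give methyl (2Z)-3-(benzoyloxy)-2-methylprop-2-enoate F1. Compound 6 and this ester are then treated with MgBr2·OEt2 and Et3N. The magnesium alkoxide of 6 binds the ester carbonyl of the dienophile, so a Lewis-acid-activated cycloaddition runs near room temperature on the same diene face. The exo preference usual for α-methyl acrylates should place the ester trans to the C9 branch and give the hydroxy ester cycloadduct F2, which lactonises under PPTS in warm toluene to 11.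

In step 16 the ketone is hindered and enolisable on both sides, and the C17 configuration rests on enolate geometry. The fallback sets out from 22 and comes back at 27. The MOM ether is removed with Me2BBr to give the α-hydroxy ketone F3. This is esterified with 2-bromopropanoyl bromide and pyridine to the C7 2-bromopropanoate F4. An intramolecular Reformatsky reaction with activated Zn in THF then closes the lactone directly to 27, with the bulky C9 branch expected to sit trans to both the C7 vinyl and the C17 methyl group.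

In step 18 the closure of a ten-membered ring onto a trisubstituted alkene next to a lactone may stall or dimerise. The fallback sets out from 25 and comes back at 28. The metathesis is run first on the more flexible, open-chain 25 with the same catalyst to give the ten-membered MOM ether methyl ester F5. The lactone is then formed on the macrocycle with Me2BBr followed by PPTS, which gives 28.

**Further compounds**
F1 | step 7 | methyl (2Z)-3-(benzoyloxy)-2-methylprop-2-enoate | COC(=O)/C(C)=C\OC(=O)c1ccccc1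
F2 | step 7 | hydroxy ester cycloadduct (methyl ester at C2, benzoate at O14, free C9–OH) | COC(=O)[C@@]1(C)[C@@H](OC(=O)c2ccccc2)CC=C(C)[C@@H]1[C@H](O)CO[Si](CC)(CC)CC
F3 | step 16 | α-hydroxy ketone (22 without MOM) | ClCC(=C)CC[C@H](O[Si](C)(C)C(C)(C)C)[C@@]1(C)[C@@H](O[Si](C)(C)C(C)(C)C)CC=C(C)[C@@H]1[C@H](O[Si](C)(C)C(C)(C)C)C(=O)[C@@H](O)C=C
F4 | step 16 | C7 2-bromopropanoate of F3 (bromide centre as a mixture) | ClCC(=C)CC[C@H](O[Si](C)(C)C(C)(C)C)[C@@]1(C)[C@@H](O[Si](C)(C)C(C)(C)C)CC=C(C)[C@@H]1[C@H](O[Si](C)(C)C(C)(C)C)C(=O)[C@@H](OC(=O)C(C)Br)C=C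
F5 | step 18 | ten-membered MOM ether methyl ester (25 after ring closure at C5=C6) | CC(C)(C)[Si](C)(C)O[C@H]1CC/C(CCl)=C\[C@H](OCOC)[C@@](O)([C@@H](C)C(=O)OC)[C@@H](O[Si](C)(C)C(C)(C)C)[C@H]2C(C)=CC[C@H](O[Si](C)(C)C(C)(C)C)[C@]12C
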